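The route rests on the central C2–C3 bond of the butanediol core (lignan C8–C8'). Both carbons lie alpha to C1 and C4, which are taken back to carboxyl level, so the bond joins two enolate carbons of like polarity. Step 4 makes it by oxidative heterocoupling with Fe(acac)3: the lithium enolate of an N-acyloxazolidinone carrying the 4-benzyloxy-3-methoxybenzyl arm is united with the lithium enolate of a benzyl ester carrying the 3-benzyloxy-4-methoxybenzyl arm. One operation joins the two unlike halves and sets both stereocentres, the first from the auxiliary, the second by relative induction. Reduction, benzoylation and hydrogenolysis finish the route.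

Key step: step 4

Assumption: in step 4 the new bond is taken to form on the face of the chelated Z-enolate anti to the C4 benzyl group of the auxiliary, as in alkylations of the same enolate; compounds 1, 2, 5, 8 and 14 are taken as commercial.

Step 1
Reactants: 1 3-(4-hydroxy-3-methoxyphenyl)propanoic acid; 2 benzyl bromide
Product: 4 3-[4-(benzyloxy)-3-methoxyphenyl]propanoic acid, via benzyl ester 3 (not isolated)
Conditions: BnBr (2.3 equiv), K2CO3, DMF, 60 °C; then aq. NaOH, MeOH, 60 °C; HCl work-up
Reagents that add atoms: benzyl bromide (2), BrCc1ccccc1; sodium hydroxide, [Na+].[OH-]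
Why: Williamson etherification with carboxylate O-alkylation benzylates both acidic sites, and saponification then frees only the acid because the aryl benzyl ether is inert to hydroxide.

Step 2
Reactants: 4 3-[4-(benzyloxy)-3-methoxyphenyl]propanoic acid; 5 (S)-4-benzyloxazolidin-2-one
Product: 7 (S)-4-benzyl-3-{3-[4-(benzyloxy)-3-methoxyphenyl]propanoyl}oxazolidin-2-one, via mixed pivalic anhydride 6 (not isolated)
Conditions: PivCl, Et3N, THF, −20 °C; then LiCl, 5, −20 °C to rt
Reagents that add atoms: pivaloyl chloride, CC(C)(C)C(Cl)=O (its acyl group is held only in intermediate 6)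
Why: Mixed-anhydride N-acylation, in which the oxazolidinone activated by LiCl and Et3N attacks the less hindered acyl carbon of the pivalic anhydride, leaving the stereocentre of 5 untouched.

Step 3
Reactants: 8 3-(3-hydroxy-4-methoxyphenyl)propanoic acid; 2 benzyl bromide
Product: 9 benzyl 3-[3-(benzyloxy)-4-methoxyphenyl]propanoate
Conditions: BnBr (2.3 equiv), K2CO3, DMF, 60 °C
Reagents that add atoms: benzyl bromide (2), BrCc1ccccc1
Why: Williamson etherification with carboxylate O-alkylation by an unhindered benzylic bromide should benzylate phenol and acid in one operation and give the ester partner directly.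

Step 4
Reactants: 7 (S)-4-benzyl-3-{3-[4-(benzyloxy)-3-methoxyphenyl]propanoyl}oxazolidin-2-one; 9 benzyl 3-[3-(benzyloxy)-4-methoxyphenyl]propanoate
Product: 12 benzyl (2R,3R)-3-[(S)-4-benzyl-2-oxooxazolidine-3-carbonyl]-2-[3-(benzyloxy)-4-methoxybenzyl]-4-[4-(benzyloxy)-3-methoxyphenyl]butanoate, via lithium imide enolate 10 (not isolated), via lithium ester enolate 11 (not isolated)
Conditions: 7 (1 equiv), 9 (2 equiv), LiN(iPr)2 (3.1 equiv), THF, −78 °C; then Fe(acac)3 (3 equiv), −78 °C to rt; chromatography
Reagents that add atoms: lithium diisopropylamide, [Li+].CC(C)[N-]C(C)C (its lithium is held only in intermediates 10 and 11; no reagent leaves atoms in 12)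
Why: Oxidative enolate heterocoupling: LiN(iPr)2 turns 7 into its chelated Z-enolate 10 and 9 into ester enolate 11, which share a mixed aggregate; Fe(acac)3 (trivalent iron) takes one electron from one enolate to give an alpha-carbonyl radical that is trapped by the neighbouring enolate, and a second equivalent oxidizes the resulting radical anion to the 1,4-dicarbonyl compound. The closest known reaction types are the Fe(acac)3-mediated heterocoupling of N-acyloxazolidinone enolates with ester or ketone enolates and the oxidative dimerization of 3-arylpropanoyl oxazolidinone enolates. No ring is closed. C3 of 12 is set by the auxiliary, because the bond forms on the face of the chelated Z-enolate anti to the C4 benzyl group, which gives R. C2 of 12 is set by relative induction: the metal-bridged aggregate holds the two C–O units synclinal, and only the like (R,R) topicity then places the two arylmethyl groups anti across the forming bond; this control should be the weaker one, and the minor C2 epimer would be removed by chromatography. The step needs cross-coupling over homocoupling, which the different aggregation and oxidation behaviour of imide and ester enolates and the twofold excess of the cheap ester 9 should secure.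

Step 5
Reactants: 12 benzyl (2R,3R)-3-[(S)-4-benzyl-2-oxooxazolidine-3-carbonyl]-2-[3-(benzyloxy)-4-methoxybenzyl]-4-[4-(benzyloxy)-3-methoxyphenyl]butanoate
Product: 13 (2R,3R)-2-[3-(benzyloxy)-4-methoxybenzyl]-3-[4-(benzyloxy)-3-methoxybenzyl]butane-1,4-diol
Conditions: LiBH4 (5 equiv), MeOH (5 equiv), THF, 0 °C to rt; aqueous work-up
Reagents that add atoms: none
Why: Hydride reduction, in which LiBH4 activated by MeOH cleaves the N-acyloxazolidinone at the exocyclic carbonyl and reduces the benzyl ester (directly or through the lactone) to the diol without touching the two stereocentres.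

Step 6
Reactants: 13 (2R,3R)-2-[3-(benzyloxy)-4-methoxybenzyl]-3-[4-(benzyloxy)-3-methoxybenzyl]butane-1,4-diol; 14 benzoyl chloride
Product: 15 (2R,3R)-2-[3-(benzyloxy)-4-methoxybenzyl]-3-[4-(benzyloxy)-3-methoxybenzyl]butane-1,4-diyl dibenzoate
Conditions: BzCl (2.5 equiv), pyridine, DMAP (cat.), CH2Cl2, 0 °C to rt
Reagents that add atoms: benzoyl chloride (14), O=C(Cl)c1ccccc1
Why: DMAP-catalysed acylation of two unhindered primary alcohols by an acid chloride, which touches no stereocentre.

Step 7
Reactants: 15 (2R,3R)-2-[3-(benzyloxy)-4-methoxybenzyl]-3-[4-(benzyloxy)-3-methoxybenzyl]butane-1,4-diyl dibenzoate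
Product: 16 (2R,3R)-2-(3-hydroxy-4-methoxybenzyl)-3-(4-hydroxy-3-methoxybenzyl)butane-1,4-diyl dibenzoate
Conditions: H2 (1 atm), 10% Pd/C, EtOAc/EtOH, rt
Reagents that add atoms: none
Why: Catalytic hydrogenolysis should cleave the two aryl benzyl ethers, while alkyl benzoates, aryl methyl ethers and the stereocentres are inert to H2 on Pd/C at ambient pressure.

Compound list
1 | 3-(4-hydroxy-3-methoxyphenyl)propanoic acid | COc1cc(CCC(=O)O)ccc1O | starting material
2 | benzyl bromide | BrCc1ccccc1 | starting material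
3 | benzyl 3-[4-(benzyloxy)-3-methoxyphenyl]propanoate | COc1cc(CCC(=O)OCc2ccccc2)ccc1OCc1ccccc1 | intermediate (not isolated)
4 | 3-[4-(benzyloxy)-3-methoxyphenyl]propanoic acid | COc1cc(CCC(=O)O)ccc1OCc1ccccc1 | intermediate
5 | (S)-4-benzyloxazolidin-2-one | O=C1N[C@@H](Cc2ccccc2)CO1 | starting material
6 | 3-[4-(benzyloxy)-3-methoxyphenyl]propanoic pivalic anhydride | COc1cc(CCC(=O)OC(=O)C(C)(C)C)ccc1OCc1ccccc1 | intermediate (not isolated)
7 | (S)-4-benzyl-3-{3-[4-(benzyloxy)-3-methoxyphenyl]propanoyl}oxazolidin-2-one | COc1cc(CCC(=O)N2[C@@H](Cc3ccccc3)COC2=O)ccc1OCc1ccccc1 | intermediate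
8 | 3-(3-hydroxy-4-methoxyphenyl)propanoic acid | COc1ccc(CCC(=O)O)cc1O | starting material
9 | benzyl 3-[3-(benzyloxy)-4-methoxyphenyl]propanoate | COc1ccc(CCC(=O)OCc2ccccc2)cc1OCc1ccccc1 | intermediate
10 | lithium Z-enolate of imide 7 (O–Li cis to the arylmethyl group) | [Li]O/C(=C\Cc1ccc(OCc2ccccc2)c(OC)c1)N1[C@@H](Cc2ccccc2)COC1=O | intermediate (not isolated)
11 | lithium enolate of ester 9 (O–Li trans to the arylmethyl group) | [Li]O/C(OCc1ccccc1)=C/Cc1ccc(OC)c(OCc2ccccc2)c1 | intermediate (not isolated)
12 | benzyl (2R,3R)-3-[(S)-4-benzyl-2-oxooxazolidine-3-carbonyl]-2-[3-(benzyloxy)-4-methoxybenzyl]-4-[4-(benzyloxy)-3-methoxyphenyl]butanoate | COc1ccc(C[C@@H](C(=O)OCc2ccccc2)[C@H](C(=O)N2[C@@H](Cc3ccccc3)COC2=O)Cc2ccc(OCc3ccccc3)c(OC)c2)cc1OCc1ccccc1 | intermediate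
13 | (2R,3R)-2-[3-(benzyloxy)-4-methoxybenzyl]-3-[4-(benzyloxy)-3-methoxybenzyl]butane-1,4-diol | COc1ccc(C[C@@H](CO)[C@H](CO)Cc2ccc(OCc3ccccc3)c(OC)c2)cc1OCc1ccccc1 | intermediate
14 | benzoyl chloride | O=C(Cl)c1ccccc1 | starting material
15 | (2R,3R)-2-[3-(benzyloxy)-4-methoxybenzyl]-3-[4-(benzyloxy)-3-methoxybenzyl]butane-1,4-diyl dibenzoate | COc1ccc(C[C@@H](COC(=O)c2ccccc2)[C@H](COC(=O)c2ccccc2)Cc2ccc(OCc3ccccc3)c(OC)c2)cc1OCc1ccccc1 | intermediate
16 | (2R,3R)-2-(3-hydroxy-4-methoxybenzyl)-3-(4-hydroxy-3-methoxybenzyl)butane-1,4-diyl dibenzoate | COc1ccc(C[C@@H](COC(=O)c2ccccc2)[C@H](COC(=O)c2ccccc2)Cc2ccc(O)c(OC)c2)cc1O | target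

Total step count: 7. Longest linear sequence: 6 steps (steps 1, 2, 4, 5, 6, 7).

Steps most likely to fail

Step 4. The likely failure is weak facial control at the ester enolate carbon, so that the C2 epimer forms in a comparable amount; homocoupling of either enolate would lower the yield further. The fallback replaces kinetic control of this centre by thermodynamic control. It sets out from 12 as it leaves step 4, mixed with its epimer benzyl (2S,3R)-3-[(S)-4-benzyl-2-oxooxazolidine-3-carbonyl]-2-[3-(benzyloxy)-4-methoxybenzyl]-4-[4-(benzyloxy)-3-methoxyphenyl]butanoate F1. LiBH4 (1.2 equiv) and H2O (1.2 equiv) in Et2O at 0 °C should reduce only the imide carbonyl and give benzyl (2R,3R)-2-[3-(benzyloxy)-4-methoxybenzyl]-3-[4-(benzyloxy)-3-methoxybenzyl]-4-hydroxybutanoate F2 and benzyl (2S,3R)-2-[3-(benzyloxy)-4-methoxybenzyl]-3-[4-(benzyloxy)-3-methoxybenzyl]-4-hydroxybutanoate F3. TsOH (cat.) in CH2Cl2 should close these to the trans lactone (3R,4R)-3-[3-(benzyloxy)-4-methoxybenzyl]-4-[4-(benzyloxy)-3-methoxybenzyl]dihydrofuran-2(3H)-one F4 and the cis lactone (3S,4R)-3-[3-(benzyloxy)-4-methoxybenzyl]-4-[4-(benzyloxy)-3-methoxybenzyl]dihydrofuran-2(3H)-one F5. DBU in toluene at 80 °C should equilibrate the lactone alpha-carbon and convert F5 into the more stable trans isomer F4. LiAlH4 in THF at 0 °C then reduces F4 to diol 13, where the fallback rejoins the route.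

Step 5. The likely failure is hydride attack at the ring carbonyl of the oxazolidinone in this hindered, doubly branched imide (ring opening to a hydroxyethyl amide), or stalling at partly reduced stages. The fallback separates auxiliary removal from reduction and sets out from 12. LiOH and H2O2 in THF/H2O at 0 °C should cleave the exocyclic imide carbonyl by hydroperoxide attack and give (2R,3R)-4-(benzyloxy)-3-[3-(benzyloxy)-4-methoxybenzyl]-2-[4-(benzyloxy)-3-methoxybenzyl]-4-oxobutanoic acid F6. LiAlH4 in THF, 0 °C to reflux, should then reduce the acid and the benzyl ester together and return to diol 13.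

Step 7. The likely failure is stalling after loss of the first benzyl group through catalyst poisoning by traces carried from earlier steps, with ring saturation on forcing. The fallback is a non-reductive Lewis-acid dealkylation and sets out from 15. BCl3 and pentamethylbenzene in CH2Cl2 at −78 °C should cleave the aryl benzyl ethers by coordination to the ether oxygen and capture of the benzyl cation by the arene, sparing alkyl benzoates and aryl methyl ethers, and return directly to 16 (new compound: none F0).

Further compounds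
F1 | step 4 | benzyl (2S,3R)-3-[(S)-4-benzyl-2-oxooxazolidine-3-carbonyl]-2-[3-(benzyloxy)-4-methoxybenzyl]-4-[4-(benzyloxy)-3-methoxyphenyl]butanoate | COc1ccc(C[C@H](C(=O)OCc2ccccc2)[C@H](C(=O)N2[C@@H](Cc3ccccc3)COC2=O)Cc2ccc(OCc3ccccc3)c(OC)c2)cc1OCc1ccccc1
F2 | step 4 | benzyl (2R,3R)-2-[3-(benzyloxy)-4-methoxybenzyl]-3-[4-(benzyloxy)-3-methoxybenzyl]-4-hydroxybutanoate | COc1ccc(C[C@@H](C(=O)OCc2ccccc2)[C@H](CO)Cc2ccc(OCc3ccccc3)c(OC)c2)cc1OCc1ccccc1
F3 | step 4 | benzyl (2S,3R)-2-[3-(benzyloxy)-4-methoxybenzyl]-3-[4-(benzyloxy)-3-methoxybenzyl]-4-hydroxybutanoate | COc1ccc(C[C@H](C(=O)OCc2ccccc2)[C@H](CO)Cc2ccc(OCc3ccccc3)c(OC)c2)cc1OCc1ccccc1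
F4 | step 4 | (3R,4R)-3-[3-(benzyloxy)-4-methoxybenzyl]-4-[4-(benzyloxy)-3-methoxybenzyl]dihydrofuran-2(3H)-one | COc1ccc(C[C@H]2C(=O)OC[C@@H]2Cc2ccc(OCc3ccccc3)c(OC)c2)cc1OCc1ccccc1
F5 | step 4 | (3S,4R)-3-[3-(benzyloxy)-4-methoxybenzyl]-4-[4-(benzyloxy)-3-methoxybenzyl]dihydrofuran-2(3H)-one | COc1ccc(C[C@@H]2C(=O)OC[C@@H]2Cc2ccc(OCc3ccccc3)c(OC)c2)cc1OCc1ccccc1
F6 | step 5 | (2R,3R)-4-(benzyloxy)-3-[3-(benzyloxy)-4-methoxybenzyl]-2-[4-(benzyloxy)-3-methoxybenzyl]-4-oxobutanoic acid | COc1ccc(C[C@@H](C(=O)OCc2ccccc2)[C@H](C(=O)O)Cc2ccc(OCc3ccccc3)c(OC)c2)cc1OCc1ccccc1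
F0 | step 7 | none | none
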